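**Retrosynthetic overview**
- The target is opened at both lactone C–O bonds to a tetrahydroxy tri-tert-butyl ester. In the forward direction both γ-lactones close in the last step, in one acid operation: ring B (C3–O onto the C1 carboxyl) and ring A (C5–O onto the C3 carboxyl).
- The C5 carbinol comes from a C5 ketone by 1,3-anti reduction directed by the free C3 tertiary hydroxyl.
- The C1 carbinol comes from an α-keto ester by Felkin–Anh reduction. The single enantiomer is obtained by vanadium-catalysed oxidative kinetic resolution of that α-hydroxy ester.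
- Key step: a one-pot cascade of a methyl ketone enolate, two silyl glyoxylates and an oxalyl chloride monoester. Each acylsilane carbon is attacked as an electrophile and, after [1,2]-Brook rearrangement, attacks the next carbonyl as a nucleophile, so C2–C3 and C1–C2 each join two carbonyl carbons.
- The methyl ketone comes from undec-10-enoic acid and methyllithium.

Assumption: 3 and 4 are bought as catalogue reagents; locants C1–C15 are those of the open-chain pentadec-14-ene-1,2,3-tricarboxylate (C1 = CH(OH), C2 and C3 = the tertiary carbinol carbons, C4 = CH2, C5 = chain carbinol); racemates (7, 8, 9) are written with the SMILES of the enantiomer that is carried on.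

**Step 1**
Reactants: 1 undec-10-enoic acid
Product: 2 dodec-11-en-2-one
Conditions: MeLi (2.2 equiv), Et2O, 0 °C → rt; inverse quench into ice-water
Reagents that add atoms: methyllithium, [Li]C
Why: Ketone synthesis from a carboxylic acid and an organolithium: the lithium carboxylate takes up one MeLi to give a gem-dilithioxy adduct that collapses to the methyl ketone only on hydrolysis, so there is no over-addition; no stereocentre is formed and the terminal alkene is inert.

**Step 2**
Reactants: 2 dodec-11-en-2-one; 3 tert-butyl 2-[tert-butyl(dimethyl)silyl]-2-oxoacetate (2.05 equiv); 4 tert-butyl 2-chloro-2-oxoacetate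
Product: 8 tri-tert-butyl (2S*,3S*)-2,3-bis[(tert-butyldimethylsilyl)oxy]-1,5-dioxopentadec-14-ene-1,2,3-tricarboxylate (racemic; t-BuO2C–CO–C(OTBS)(CO2t-Bu)–C(OTBS)(CO2t-Bu)–CH2–CO–(CH2)8CH=CH2), via lithium enolate 5 (not isolated), via first Brook enolate 6 (not isolated), via second Brook enolate 7 (not isolated)
Conditions: LDA (commercial, 1.05 equiv), THF, −78 °C; cannulate onto 3 in THF, −78 → −45 °C; recool to −78 °C, add 4 (2 equiv), → −30 °C; aq. NH4Cl
Reagents that add atoms: none
Why: Proposed new method: the kinetic (methyl-side) enolate 5 adds to the acylsilane carbonyl of 3 and the alkoxide undergoes [1,2]-Brook rearrangement, so the former carbonyl carbon C3 becomes glycolate enolate 6, which adds to a second 3 (C3 becomes stereogenic, racemic); a second Brook shift makes C2 nucleophilic in 7, which is too hindered to take a third acylsilane and is C-acylated by 4 on the enolate face anti to the C3–CH2 bond with the C3–OSi bond in the enolate plane and the C3 ester outside, giving the meso-type (2S*,3S*) array; the closest known reactions are the controlled silyl glyoxylate double Brook/aldol cascade started by vinylmagnesium bromide and ended by tert-butyl glyoxylate, ketone-enolate-initiated silyl glyoxylate couplings, and Claisen acylation of such Brook enolates by β-lactones.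

**Step 3**
Reactants: 8 tri-tert-butyl (2S*,3S*)-2,3-bis[(tert-butyldimethylsilyl)oxy]-1,5-dioxopentadec-14-ene-1,2,3-tricarboxylate
Product: 9 tri-tert-butyl (1R*,2R*,3S*)-2,3-bis[(tert-butyldimethylsilyl)oxy]-1-hydroxy-5-oxopentadec-14-ene-1,2,3-tricarboxylate (racemic)
Conditions: NaBH4 (1 equiv), THF/MeOH 4:1, −78 °C, 30 min; AcOH quench at −78 °C
Reagents that add atoms: none
Why: Chemoselective borohydride reduction of the α-keto ester carbonyl (the C5 dialkyl ketone is much slower at −78 °C) under polar Felkin–Anh (equally Cornforth) control: the C2–OSi bond lies anti to the incoming hydride, which passes the C2 ester and not the quaternary C3, giving the (1R*) carbinol; non-chelating Na+/MeOH is used because Cram-chelate delivery would give the C1 epimer.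

**Step 4**
Reactants: 9 tri-tert-butyl (1R*,2R*,3S*)-2,3-bis[(tert-butyldimethylsilyl)oxy]-1-hydroxy-5-oxopentadec-14-ene-1,2,3-tricarboxylate (racemic)
Product: 10 tri-tert-butyl (1R,2R,3S)-2,3-bis[(tert-butyldimethylsilyl)oxy]-1-hydroxy-5-oxopentadec-14-ene-1,2,3-tricarboxylate
Conditions: VO(Oi-Pr)3 (5 mol %), (S)-2,4-di-tert-butyl-6-{[(1-hydroxy-3,3-dimethylbutan-2-yl)imino]methyl}phenol (5.5 mol %), O2 (1 atm), acetone, rt, to about 55% conversion
Reagents that add atoms: none
Why: Vanadium-catalysed aerobic oxidative kinetic resolution of an α-hydroxy ester: the chiral V(V)–Schiff base complex chelates the hydroxy ester and oxidises the (1S)-enantiomer to the keto ester much faster, so the (1R,2R,3S)-enantiomer is recovered in high ee, as known for the vinyl analogue of this silyl glyoxylate dimer; the sense (S-ligand leaves the R-carbinol) is my expectation and is checked on the first run, with the (R)-ligand used if it is opposite.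

**Step 5**
Reactants: 10 tri-tert-butyl (1R,2R,3S)-2,3-bis[(tert-butyldimethylsilyl)oxy]-1-hydroxy-5-oxopentadec-14-ene-1,2,3-tricarboxylate
Product: 11 tri-tert-butyl (1R,2R,3S)-1,2,3-trihydroxy-5-oxopentadec-14-ene-1,2,3-tricarboxylate
Conditions: HF·pyridine (excess), THF/pyridine, 0 °C → rt (plastic vessel)
Reagents that add atoms: none
Why: Fluoride-driven Si–O cleavage of both tertiary silyl ethers under acidic, alkoxide-free conditions, which avoids retro-aldol cleavage of the β-hydroxy ketone and β-hydroxy esters; tert-butyl esters, ketone and alkene are untouched and no stereocentre is affected.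

**Step 6**
Reactants: 11 tri-tert-butyl (1R,2R,3S)-1,2,3-trihydroxy-5-oxopentadec-14-ene-1,2,3-tricarboxylate
Product: 12 tri-tert-butyl (1R,2R,3S,5R)-1,2,3,5-tetrahydroxypentadec-14-ene-1,2,3-tricarboxylate
Conditions: Me4NBH(OAc)3 (5 equiv), MeCN/AcOH 1:1, −30 → −20 °C
Reagents that add atoms: none
Why: Evans–Saksena hydroxyl-directed reduction: the C3 hydroxyl exchanges onto boron and delivers hydride intramolecularly through a chair in which the C6 chain and the bulky C2 carbon are equatorial and the C3 ester is axial, giving the 3,5-anti diol, that is (5R); esters and the alkene are inert to the reagent.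

**Step 7**
Reactants: 12 tri-tert-butyl (1R,2R,3S,5R)-1,2,3,5-tetrahydroxypentadec-14-ene-1,2,3-tricarboxylate
Product: 13 (3R,4R,5S,8R)-8-(dec-9-en-1-yl)-3,4-dihydroxy-2,6-dioxo-1,7-dioxaspiro[4.4]nonane-4-carboxylic acid (CNP0281847.1)
Conditions: TFA/CH2Cl2 1:2, 0 °C → rt, 4 h; evaporate; PhMe, 60 °C
Reagents that add atoms: none
Why: Acidolysis of the three tert-butyl esters followed by double acid-catalysed γ-lactonisation (C5–OH onto the C3 carboxyl, C3–OH onto the C1 carboxyl); the spiro bis-γ-lactone is the thermodynamic sink, the C2 acid stays free because it can only form a β- or δ-lactone, no stereocentre is touched, and short exposure keeps the terminal alkene intact.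

**Compound list**
1 | undec-10-enoic acid | C=CCCCCCCCCC(=O)O | starting material
2 | dodec-11-en-2-one | C=CCCCCCCCCC(C)=O | intermediate
3 | tert-butyl 2-[tert-butyl(dimethyl)silyl]-2-oxoacetate (silyl glyoxylate) | CC(C)(C)OC(=O)C(=O)[Si](C)(C)C(C)(C)C | starting material
4 | tert-butyl 2-chloro-2-oxoacetate | CC(C)(C)OC(=O)C(Cl)=O | starting material
5 | lithium dodeca-1,11-dien-2-olate | C=CCCCCCCCCC(=C)O[Li] | intermediate (not isolated)
6 | lithium enolate of tert-butyl 2-[(tert-butyldimethylsilyl)oxy]-4-oxotetradec-13-enoate (enolate geometry not assigned) | C=CCCCCCCCCC(=O)CC(O[Si](C)(C)C(C)(C)C)=C(O[Li])OC(C)(C)C | intermediate (not isolated)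
7 | lithium enolate (at C2) of di-tert-butyl (3S*)-2,3-bis[(tert-butyldimethylsilyl)oxy]-2-(2-oxododec-11-en-1-yl)butanedioate (racemic, enolate geometry not assigned) | C=CCCCCCCCCC(=O)C[C@@](O[Si](C)(C)C(C)(C)C)(C(=O)OC(C)(C)C)C(O[Si](C)(C)C(C)(C)C)=C(O[Li])OC(C)(C)C | intermediate (not isolated)
8 | tri-tert-butyl (2S*,3S*)-2,3-bis[(tert-butyldimethylsilyl)oxy]-1,5-dioxopentadec-14-ene-1,2,3-tricarboxylate (racemic) | C=CCCCCCCCCC(=O)C[C@@](O[Si](C)(C)C(C)(C)C)(C(=O)OC(C)(C)C)[C@@](O[Si](C)(C)C(C)(C)C)(C(=O)OC(C)(C)C)C(=O)C(=O)OC(C)(C)C | intermediate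
9 | tri-tert-butyl (1R*,2R*,3S*)-2,3-bis[(tert-butyldimethylsilyl)oxy]-1-hydroxy-5-oxopentadec-14-ene-1,2,3-tricarboxylate (racemic) | C=CCCCCCCCCC(=O)C[C@@](O[Si](C)(C)C(C)(C)C)(C(=O)OC(C)(C)C)[C@@](O[Si](C)(C)C(C)(C)C)(C(=O)OC(C)(C)C)[C@@H](O)C(=O)OC(C)(C)C | intermediate
10 | tri-tert-butyl (1R,2R,3S)-2,3-bis[(tert-butyldimethylsilyl)oxy]-1-hydroxy-5-oxopentadec-14-ene-1,2,3-tricarboxylate (single enantiomer) | C=CCCCCCCCCC(=O)C[C@@](O[Si](C)(C)C(C)(C)C)(C(=O)OC(C)(C)C)[C@@](O[Si](C)(C)C(C)(C)C)(C(=O)OC(C)(C)C)[C@@H](O)C(=O)OC(C)(C)C | intermediate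
11 | tri-tert-butyl (1R,2R,3S)-1,2,3-trihydroxy-5-oxopentadec-14-ene-1,2,3-tricarboxylate | C=CCCCCCCCCC(=O)C[C@@](O)(C(=O)OC(C)(C)C)[C@@](O)(C(=O)OC(C)(C)C)[C@@H](O)C(=O)OC(C)(C)C | intermediate
12 | tri-tert-butyl (1R,2R,3S,5R)-1,2,3,5-tetrahydroxypentadec-14-ene-1,2,3-tricarboxylate | C=CCCCCCCCC[C@@H](O)C[C@@](O)(C(=O)OC(C)(C)C)[C@@](O)(C(=O)OC(C)(C)C)[C@@H](O)C(=O)OC(C)(C)C | intermediate
13 | (3R,4R,5S,8R)-8-(dec-9-en-1-yl)-3,4-dihydroxy-2,6-dioxo-1,7-dioxaspiro[4.4]nonane-4-carboxylic acid | C=CCCCCCCCC[C@@H]1C[C@@]2(OC(=O)[C@H](O)[C@]2(O)C(=O)O)C(=O)O1 | target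

**Totals**
Total step count: 7. Longest linear sequence: 7 steps (1 → 13).

**Steps most likely to fail and fallbacks**

Step 2 (cascade; risks are proton transfer from the ketone α-CH2 groups to the Brook enolates and O- instead of C-acylation by the acid chloride). The fallback sets out from 2 (with 3) and comes back at 8. The same enolate/double silyl glyoxylate sequence is ended with tert-butyl glyoxylate, an aldol termination that has direct precedent, to give tri-tert-butyl 2,3-bis[(tert-butyldimethylsilyl)oxy]-1-hydroxy-5-oxopentadec-14-ene-1,2,3-tricarboxylate F1 as a C1-epimer mixture. The C1 configuration is irrelevant here, because Dess–Martin oxidation of the secondary alcohol then gives 8.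

Step 3 (facial selectivity at C1). The fallback sets out from 8 and comes back at 9. If borohydride gives mainly the C1 epimer, tri-tert-butyl (1S*,2R*,3S*)-2,3-bis[(tert-butyldimethylsilyl)oxy]-1-hydroxy-5-oxopentadec-14-ene-1,2,3-tricarboxylate F2, the carbinol is corrected by substitution instead of by face selection. Tf2O/pyridine gives the C1 triflate, tri-tert-butyl (1S*,2R*,3S*)-2,3-bis[(tert-butyldimethylsilyl)oxy]-5-oxo-1-[(trifluoromethanesulfonyl)oxy]pentadec-14-ene-1,2,3-tricarboxylate F3. KNO2/18-crown-6 in DMF displaces it with inversion (C2 has no β-hydrogen, so elimination is impossible; α-triflyloxy esters next to a quaternary carbon are known to undergo SN2) to give the nitrite ester, tri-tert-butyl (1R*,2R*,3S*)-2,3-bis[(tert-butyldimethylsilyl)oxy]-1-(nitrosooxy)-5-oxopentadec-14-ene-1,2,3-tricarboxylate F4, which hydrolyses on aqueous work-up to 9.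

Step 5 (slow cleavage of two hindered tertiary silyl ethers, or lactonisation that would remove the directing C3–OH). The fallback sets out from 10 and comes back at 13. The C5 ketone is reduced with the silyl ethers in place under reagent control, (S)-Me-CBS (cat.)/BH3·SMe2, with the CH2–C3 arm acting as the large group. This gives tri-tert-butyl (1R,2R,3S,5R)-2,3-bis[(tert-butyldimethylsilyl)oxy]-1,5-dihydroxypentadec-14-ene-1,2,3-tricarboxylate F5. TFA/H2O 9:1 then removes silyl ethers and tert-butyl esters together and closes both lactones to 13.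

**Further compounds**
F1 | step 2 | tri-tert-butyl (2R*,3S*)-2,3-bis[(tert-butyldimethylsilyl)oxy]-1-hydroxy-5-oxopentadec-14-ene-1,2,3-tricarboxylate (racemic, C1 epimer mixture) | C=CCCCCCCCCC(=O)C[C@@](O[Si](C)(C)C(C)(C)C)(C(=O)OC(C)(C)C)[C@@](O[Si](C)(C)C(C)(C)C)(C(=O)OC(C)(C)C)C(O)C(=O)OC(C)(C)C
F2 | step 3 | tri-tert-butyl (1S*,2R*,3S*)-2,3-bis[(tert-butyldimethylsilyl)oxy]-1-hydroxy-5-oxopentadec-14-ene-1,2,3-tricarboxylate (racemic) | C=CCCCCCCCCC(=O)C[C@@](O[Si](C)(C)C(C)(C)C)(C(=O)OC(C)(C)C)[C@@](O[Si](C)(C)C(C)(C)C)(C(=O)OC(C)(C)C)[C@H](O)C(=O)OC(C)(C)C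
F3 | step 3 | tri-tert-butyl (1S*,2R*,3S*)-2,3-bis[(tert-butyldimethylsilyl)oxy]-5-oxo-1-[(trifluoromethanesulfonyl)oxy]pentadec-14-ene-1,2,3-tricarboxylate (racemic) | C=CCCCCCCCCC(=O)C[C@@](O[Si](C)(C)C(C)(C)C)(C(=O)OC(C)(C)C)[C@@](O[Si](C)(C)C(C)(C)C)(C(=O)OC(C)(C)C)[C@H](OS(=O)(=O)C(F)(F)F)C(=O)OC(C)(C)C
F4 | step 3 | tri-tert-butyl (1R*,2R*,3S*)-2,3-bis[(tert-butyldimethylsilyl)oxy]-1-(nitrosooxy)-5-oxopentadec-14-ene-1,2,3-tricarboxylate (racemic, not isolated) | C=CCCCCCCCCC(=O)C[C@@](O[Si](C)(C)C(C)(C)C)(C(=O)OC(C)(C)C)[C@@](O[Si](C)(C)C(C)(C)C)(C(=O)OC(C)(C)C)[C@@H](ON=O)C(=O)OC(C)(C)C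
F5 | step 5 | tri-tert-butyl (1R,2R,3S,5R)-2,3-bis[(tert-butyldimethylsilyl)oxy]-1,5-dihydroxypentadec-14-ene-1,2,3-tricarboxylate | C=CCCCCCCCC[C@@H](O)C[C@@](O[Si](C)(C)C(C)(C)C)(C(=O)OC(C)(C)C)[C@@](O[Si](C)(C)C(C)(C)C)(C(=O)OC(C)(C)C)[C@@H](O)C(=O)OC(C)(C)C
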